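**Pinophilin G – total synthesis plan (three fragments, 16 steps)**

Assumption: the SMILES is read as 7S,8S,8aS (isochromene numbering C1, O2, C3, C4, C4a, C5–C8, C8a), with 7-OH, 8-acyloxy and 8a-H on one face and an E side chain. These locants are used throughout.

**Retrosynthetic overview**
1. Target ⇐ protected bicycle by one acidolysis (two MOM ethers, TES ether, tert-butyl ester).
2. Pyran ring (formed last): O2–C3 bond by 6-endo cyclisation of the C1 alcohol onto a 3-alkynylcyclohexenone.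
3. C4a–C4 bond: Pd-catalysed alkynyl Mizoroki–Heck coupling of a cyclohex-2-enone with a bromo-enyne ester (itself made by Sonogashira coupling).
4. C8 ester: acylation of a cis-diol with MOM-protected orsellinoyl fluoride; the arene is built separately from methyl acetoacetate and methyl crotonate.
5. Carbocycle (formed first): organocatalytic Michael/aldol annulation sets C8a, then anti-selective OsO4 dihydroxylation sets C7 and C8.

**Aryl acid fragment**

Step 1
Reactants: 1 methyl acetoacetate; 2 methyl (E)-but-2-enoate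
Product: 4 methyl 6-methyl-2,4-dioxocyclohexane-1-carboxylate, via Michael adduct 3 (not isolated)
Conditions: NaOMe (1.1 equiv), MeOH, reflux; then 2 M HCl, 0 °C
Reagents that add atoms: none
Why: Michael addition of the acetoacetate enolate to the crotonate followed by intramolecular Claisen condensation of the acetyl methyl onto the distal ester is the classical entry to dihydroorsellinates, and its stereocentres are erased on aromatisation.

Step 2
Reactants: 4 methyl 6-methyl-2,4-dioxocyclohexane-1-carboxylate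
Product: 6 methyl 2,4-dihydroxy-6-methylbenzoate, via bromo dione 5 (not isolated)
Conditions: Br2 (1.05 equiv), DMF, 0 °C; then 80 °C
Reagents that add atoms: none
Why: Bromination at the doubly activated C3 and loss of two HBr with tautomerisation (oxidative aromatisation of a cyclohexane-1,3-dione) gives the resorcylate, driven by aromaticity.

Step 3
Reactants: 6 methyl 2,4-dihydroxy-6-methylbenzoate
Product: 7 methyl 2,4-bis(methoxymethoxy)-6-methylbenzoate
Conditions: NaH (2.5 equiv), MOMCl (2.5 equiv), DMF, 0 °C to rt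
Reagents that add atoms: chloromethyl methyl ether, COCCl
Why: Williamson O-alkylation of both phenoxides (MOM protection), with NaH needed to break the hydrogen bond of the ortho phenol.

Step 4
Reactants: 7 methyl 2,4-bis(methoxymethoxy)-6-methylbenzoate
Product: 8 2,4-bis(methoxymethoxy)-6-methylbenzoic acid
Conditions: KOH (5 equiv), MeOH/H2O (3:1), 70 °C; then 1 M HCl to pH 4, 0 °C
Reagents that add atoms: potassium hydroxide, [K+].[OH-]
Why: Saponification of the hindered benzoate needs heat but the MOM acetals are base-stable and survive the cold, brief acidification.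

**Bromo-enyne fragment**

Step 5
Reactants: 9 (E)-3-iodoprop-2-enoic acid
Product: 10 tert-butyl (E)-3-iodoprop-2-enoate
Conditions: tert-butyl 2,2,2-trichloroacetimidate (2 equiv), CH2Cl2/cyclohexane, rt
Reagents that add atoms: tert-butyl 2,2,2-trichloroacetimidate, CC(C)(C)OC(=N)C(Cl)(Cl)Cl
Why: Acid-promoted tert-butyl transfer from the imidate esterifies the acid without a nucleophile or base that could attack the β-iodoacrylate, so the E geometry is kept.

Step 6
Reactants: 10 tert-butyl (E)-3-iodoprop-2-enoate; 11 ethynyltrimethylsilane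
Product: 12 tert-butyl (E)-5-(trimethylsilyl)pent-2-en-4-ynoate
Conditions: PdCl2(PPh3)2 (2 mol %), CuI (4 mol %), Et3N (3 equiv), THF, 0 °C to rt
Reagents that add atoms: none
Why: Sonogashira coupling of a vinyl iodide proceeds with retention of the E geometry and forms the future C3–side-chain bond.

Step 7
Reactants: 12 tert-butyl (E)-5-(trimethylsilyl)pent-2-en-4-ynoate
Product: 13 tert-butyl (E)-5-bromopent-2-en-4-ynoate
Conditions: NBS (1.2 equiv), AgNO3 (10 mol %), acetone, rt, dark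
Reagents that add atoms: N-bromosuccinimide, O=C1CCC(=O)N1Br
Why: Silver-catalysed bromodesilylation converts the alkynylsilane directly into the 1-bromoalkyne via a silver acetylide.

**Core, fragment union and endgame**

Step 8
Reactants: 14 propane-1,3-diol
Product: 15 3-[(4-methoxybenzyl)oxy]propan-1-ol
Conditions: 14 (3 equiv), NaH (1.0 equiv), PMBCl (1.0 equiv), n-Bu4NI (cat.), THF/DMF, 0 °C to rt
Reagents that add atoms: 4-methoxybenzyl chloride, COc1ccc(CCl)cc1
Why: Williamson etherification with excess diol gives the mono-PMB ether, whose oxygen becomes O2 of the target.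

Step 9
Reactants: 15 3-[(4-methoxybenzyl)oxy]propan-1-ol
Product: 16 3-[(4-methoxybenzyl)oxy]propanal
Conditions: TEMPO (10 mol %), PhI(OAc)2 (1.1 equiv), CH2Cl2, rt
Reagents that add atoms: none
Why: Oxoammonium (TEMPO) oxidation stops cleanly at the aldehyde under near-neutral conditions that spare the PMB ether.

Step 10
Reactants: 16 3-[(4-methoxybenzyl)oxy]propanal; 17 pent-1-en-3-one
Product: 19 (R)-4-{[(4-methoxybenzyl)oxy]methyl}-2-methylcyclohex-2-en-1-one, via keto aldehyde 18 (not isolated)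
Conditions: (S)-2-[diphenyl(trimethylsilyloxy)methyl]pyrrolidine (10 mol %), ethyl 3,4-dihydroxybenzoate (20 mol %), 17 (1.5 equiv), neat, 4 °C; then LiOH·H2O (20 mol %), i-PrOH, rt
Reagents that add atoms: none
Why: Enamine-mediated asymmetric Michael addition (diarylprolinol silyl ether catalysis) followed by intramolecular aldol condensation (Robinson-type annulation), in which the E-enamine is attacked on the face remote from the CPh2OTMS group to give (S)-18 and hence the C8a stereocentre.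

Step 11
Reactants: 19 (R)-4-{[(4-methoxybenzyl)oxy]methyl}-2-methylcyclohex-2-en-1-one
Product: 20 (2S,3S,4S)-2,3-dihydroxy-4-{[(4-methoxybenzyl)oxy]methyl}-2-methylcyclohexan-1-one
Conditions: OsO4 (4 mol %), NMO (1.5 equiv), acetone/H2O (5:1), rt
Reagents that add atoms: N-methylmorpholine N-oxide, C[N+]1([O-])CCOCC1; water, O
Why: Upjohn syn-dihydroxylation of the enone occurs on the face anti to the adjacent C8a side arm, setting C7 and C8 as a cis-diol trans to the CH2OPMB group.

Step 12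
Reactants: 8 2,4-bis(methoxymethoxy)-6-methylbenzoic acid; 20 (2S,3S,4S)-2,3-dihydroxy-4-{[(4-methoxybenzyl)oxy]methyl}-2-methylcyclohexan-1-one
Product: 22 (1S,2S,6S)-2-hydroxy-6-{[(4-methoxybenzyl)oxy]methyl}-2-methyl-3-oxocyclohexyl 2,4-bis(methoxymethoxy)-6-methylbenzoate, via acyl fluoride 21 (not isolated)
Conditions: 8, cyanuric fluoride (1.0 equiv), pyridine, CH2Cl2, −10 °C; then 20, DMAP (2 equiv), i-Pr2NEt (3 equiv), CH2Cl2, 40 °C
Reagents that add atoms: none
Why: The small, MOM-compatible acyl fluoride esterifies the hindered secondary C8 hydroxyl under DMAP catalysis (nucleophilic acyl substitution) while the tertiary C7 hydroxyl is inert, and no strong base is present that could trigger retro-aldol opening.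

Step 13
Reactants: 22 (1S,2S,6S)-2-hydroxy-6-{[(4-methoxybenzyl)oxy]methyl}-2-methyl-3-oxocyclohexyl 2,4-bis(methoxymethoxy)-6-methylbenzoate
Product: 24 (1S,2S,6S)-6-{[(4-methoxybenzyl)oxy]methyl}-2-methyl-3-oxo-2-[(triethylsilyl)oxy]cyclohex-4-en-1-yl 2,4-bis(methoxymethoxy)-6-methylbenzoate, via bis-silyl compound 23 (not isolated)
Conditions: TESOTf (3 equiv), Et3N (5 equiv), CH2Cl2, −78 to 0 °C; then Pd(OAc)2 (1.1 equiv), MeCN, rt
Reagents that add atoms: triethylsilyl trifluoromethanesulfonate, CC[Si](CC)(CC)OS(=O)(=O)C(F)(F)F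
Why: Saegusa–Ito oxidation, in which soft enolisation can only go toward C5 because C7 is quaternary, so the C5=C4a enone forms regiospecifically while the same reagent caps the tertiary alcohol as its TES ether.

Step 14
Reactants: 24 (1S,2S,6S)-6-{[(4-methoxybenzyl)oxy]methyl}-2-methyl-3-oxo-2-[(triethylsilyl)oxy]cyclohex-4-en-1-yl 2,4-bis(methoxymethoxy)-6-methylbenzoate; 13 tert-butyl (E)-5-bromopent-2-en-4-ynoate
Product: 25 tert-butyl (E)-5-[(4S,5S,6S)-5-{[2,4-bis(methoxymethoxy)-6-methylbenzoyl]oxy}-6-{[(4-methoxybenzyl)oxy]methyl}-4-methyl-3-oxo-4-[(triethylsilyl)oxy]cyclohex-1-en-1-yl]pent-2-en-4-ynoate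
Conditions: Pd(OAc)2 (10 mol %), n-Bu4NCl (1 equiv), NaHCO3 (2.5 equiv), 4 Å MS, DMF, 45 °C, slow addition of 13 (2 equiv)
Reagents that add atoms: none
Why: Proposed new method: an alkynyl Mizoroki–Heck coupling on a cyclic enone, in which zerovalent palladium inserts into the C(sp)–Br bond of 13, the alkynyl–Pd species adds syn across C4a=C5 with the alkynyl group at the β-carbon C4a anti to the C8a side arm, the C5-bound Pd enolate equilibrates through its O-bound form so that syn β-hydride elimination of the C4a–H restores the enone, and bicarbonate takes up HBr, forming the C4a–C4 bond without touching C8a; the closest known reactions are Heck arylation of cyclohex-2-enones to 3-arylcyclohexenones under ligand-free phase-transfer conditions and Pd-catalysed Heck-type coupling of 1-bromoalkynes with acrylates to give enynes.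

Step 15
Reactants: 25 tert-butyl (E)-5-[(4S,5S,6S)-5-{[2,4-bis(methoxymethoxy)-6-methylbenzoyl]oxy}-6-{[(4-methoxybenzyl)oxy]methyl}-4-methyl-3-oxo-4-[(triethylsilyl)oxy]cyclohex-1-en-1-yl]pent-2-en-4-ynoate
Product: 27 (7S,8S,8aS)-3-[(E)-3-tert-butoxy-3-oxoprop-1-en-1-yl]-7-methyl-6-oxo-7-[(triethylsilyl)oxy]-1,7,8,8a-tetrahydro-6H-isochromen-8-yl 2,4-bis(methoxymethoxy)-6-methylbenzoate, via primary alcohol 26 (not isolated)
Conditions: DDQ (1.3 equiv), CH2Cl2/pH 7 buffer (10:1), 0 °C to rt; NaHCO3 wash; then Ph3PAuNTf2 (5 mol %), CH2Cl2, 0 °C to rt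
Reagents that add atoms: none
Why: Oxidative PMB cleavage followed by gold-catalysed 6-endo-dig hydroalkoxylation (a formal 1,6-oxa-Michael addition), in which the C1 hydroxyl attacks C3, the alkyne carbon δ to the ring ketone, to give the dienol ether conjugated with the enone under non-basic conditions that leave C8a untouched.

Step 16
Reactants: 27 (7S,8S,8aS)-3-[(E)-3-tert-butoxy-3-oxoprop-1-en-1-yl]-7-methyl-6-oxo-7-[(triethylsilyl)oxy]-1,7,8,8a-tetrahydro-6H-isochromen-8-yl 2,4-bis(methoxymethoxy)-6-methylbenzoate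
Product: 28 (E)-3-[(7S,8S,8aS)-8-[(2,4-dihydroxy-6-methylbenzoyl)oxy]-7-hydroxy-7-methyl-6-oxo-1,7,8,8a-tetrahydro-6H-isochromen-3-yl]prop-2-enoic acid (Pinophilin G)
Conditions: TFA/CH2Cl2/H2O (10:30:1), 0 °C to rt
Reagents that add atoms: none
Why: Brønsted acidolysis removes the tert-butyl ester, both MOM acetals and the tertiary TES ether in one operation, while the hindered aryl ester, the push–pull dienol ether and the three stereocentres are inert to non-basic conditions.

**Compound list**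
1 | methyl acetoacetate | CC(=O)CC(=O)OC | starting material
2 | methyl (E)-but-2-enoate (methyl crotonate) | C/C=C/C(=O)OC | starting material
3 | dimethyl 2-acetyl-3-methylpentanedioate (stereoisomer mixture) | COC(=O)CC(C)C(C(C)=O)C(=O)OC | intermediate (not isolated)
4 | methyl 6-methyl-2,4-dioxocyclohexane-1-carboxylate (stereoisomer/tautomer mixture) | COC(=O)C1C(C)CC(=O)CC1=O | intermediate
5 | methyl 3-bromo-6-methyl-2,4-dioxocyclohexane-1-carboxylate (stereoisomer mixture) | COC(=O)C1C(C)CC(=O)C(Br)C1=O | intermediate (not isolated)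
6 | methyl 2,4-dihydroxy-6-methylbenzoate (methyl orsellinate) | COC(=O)c1c(C)cc(O)cc1O | intermediate
7 | methyl 2,4-bis(methoxymethoxy)-6-methylbenzoate | COCOc1cc(C)c(C(=O)OC)c(OCOC)c1 | intermediate
8 | 2,4-bis(methoxymethoxy)-6-methylbenzoic acid | COCOc1cc(C)c(C(=O)O)c(OCOC)c1 | intermediate
9 | (E)-3-iodoprop-2-enoic acid | OC(=O)/C=C/I | starting material
10 | tert-butyl (E)-3-iodoprop-2-enoate | CC(C)(C)OC(=O)/C=C/I | intermediate
11 | ethynyltrimethylsilane | C#C[Si](C)(C)C | starting material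
12 | tert-butyl (E)-5-(trimethylsilyl)pent-2-en-4-ynoate | CC(C)(C)OC(=O)/C=C/C#C[Si](C)(C)C | intermediate
13 | tert-butyl (E)-5-bromopent-2-en-4-ynoate | CC(C)(C)OC(=O)/C=C/C#CBr | intermediate
14 | propane-1,3-diol | OCCCO | starting material
15 | 3-[(4-methoxybenzyl)oxy]propan-1-ol | COc1ccc(COCCCO)cc1 | intermediate
16 | 3-[(4-methoxybenzyl)oxy]propanal | COc1ccc(COCCC=O)cc1 | intermediate
17 | pent-1-en-3-one (ethyl vinyl ketone) | CCC(=O)C=C | starting material
18 | (S)-2-{[(4-methoxybenzyl)oxy]methyl}-5-oxoheptanal | O=C[C@H](COCc1ccc(OC)cc1)CCC(=O)CC | intermediate (not isolated)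
19 | (R)-4-{[(4-methoxybenzyl)oxy]methyl}-2-methylcyclohex-2-en-1-one | O=C1C(C)=C[C@H](COCc2ccc(OC)cc2)CC1 | intermediate
20 | (2S,3S,4S)-2,3-dihydroxy-4-{[(4-methoxybenzyl)oxy]methyl}-2-methylcyclohexan-1-one | O[C@H]1[C@H](COCc2ccc(OC)cc2)CCC(=O)[C@@]1(C)O | intermediate
21 | 2,4-bis(methoxymethoxy)-6-methylbenzoyl fluoride | COCOc1cc(C)c(C(F)=O)c(OCOC)c1 | intermediate (not isolated)
22 | (1S,2S,6S)-2-hydroxy-6-{[(4-methoxybenzyl)oxy]methyl}-2-methyl-3-oxocyclohexyl 2,4-bis(methoxymethoxy)-6-methylbenzoate | Cc1cc(OCOC)cc(OCOC)c1C(=O)O[C@H]1[C@H](COCc2ccc(OC)cc2)CCC(=O)[C@@]1(C)O | intermediate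
23 | (1S,2S,6S)-6-{[(4-methoxybenzyl)oxy]methyl}-2-methyl-2,3-bis[(triethylsilyl)oxy]cyclohex-3-en-1-yl 2,4-bis(methoxymethoxy)-6-methylbenzoate | Cc1cc(OCOC)cc(OCOC)c1C(=O)O[C@H]1[C@H](COCc2ccc(OC)cc2)CC=C(O[Si](CC)(CC)CC)[C@@]1(C)O[Si](CC)(CC)CC | intermediate (not isolated)
24 | (1S,2S,6S)-6-{[(4-methoxybenzyl)oxy]methyl}-2-methyl-3-oxo-2-[(triethylsilyl)oxy]cyclohex-4-en-1-yl 2,4-bis(methoxymethoxy)-6-methylbenzoate | Cc1cc(OCOC)cc(OCOC)c1C(=O)O[C@H]1[C@H](COCc2ccc(OC)cc2)C=CC(=O)[C@@]1(C)O[Si](CC)(CC)CC | intermediate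
25 | tert-butyl (E)-5-[(4S,5S,6S)-5-{[2,4-bis(methoxymethoxy)-6-methylbenzoyl]oxy}-6-{[(4-methoxybenzyl)oxy]methyl}-4-methyl-3-oxo-4-[(triethylsilyl)oxy]cyclohex-1-en-1-yl]pent-2-en-4-ynoate | Cc1cc(OCOC)cc(OCOC)c1C(=O)O[C@H]1[C@H](COCc2ccc(OC)cc2)C(C#C/C=C/C(=O)OC(C)(C)C)=CC(=O)[C@@]1(C)O[Si](CC)(CC)CC | intermediate
26 | tert-butyl (E)-5-[(4S,5S,6S)-5-{[2,4-bis(methoxymethoxy)-6-methylbenzoyl]oxy}-6-(hydroxymethyl)-4-methyl-3-oxo-4-[(triethylsilyl)oxy]cyclohex-1-en-1-yl]pent-2-en-4-ynoate | Cc1cc(OCOC)cc(OCOC)c1C(=O)O[C@H]1[C@H](CO)C(C#C/C=C/C(=O)OC(C)(C)C)=CC(=O)[C@@]1(C)O[Si](CC)(CC)CC | intermediate (not isolated)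
27 | (7S,8S,8aS)-3-[(E)-3-tert-butoxy-3-oxoprop-1-en-1-yl]-7-methyl-6-oxo-7-[(triethylsilyl)oxy]-1,7,8,8a-tetrahydro-6H-isochromen-8-yl 2,4-bis(methoxymethoxy)-6-methylbenzoate | Cc1cc(OCOC)cc(OCOC)c1C(=O)O[C@H]1[C@@H]2COC(/C=C/C(=O)OC(C)(C)C)=CC2=CC(=O)[C@@]1(C)O[Si](CC)(CC)CC | intermediate
28 | (E)-3-[(7S,8S,8aS)-8-[(2,4-dihydroxy-6-methylbenzoyl)oxy]-7-hydroxy-7-methyl-6-oxo-1,7,8,8a-tetrahydro-6H-isochromen-3-yl]prop-2-enoic acid (Pinophilin G) | Cc1cc(O)cc(O)c1C(=O)O[C@H]1[C@@H]2COC(/C=C/C(=O)O)=CC2=CC(=O)[C@@]1(C)O | target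

**Totals**
Total step count: 16.
Longest linear sequence: 9 steps (steps 8 to 16; the arene branch, steps 1 to 4 followed by 12 to 16, is equally long).

**Three steps most likely to fail, with fallbacks**

Step 14 (the proposed alkynyl Heck coupling). The alkynyl–Pd species may homocouple or insert too slowly, or the Pd enolate may be protonated instead of eliminating. The fallback uses known chemistry, sets out from 24 and 12 and comes back at 25. Compound 12 is desilylated (K2CO3 cat., MeOH, 0 °C) to tert-butyl (E)-pent-2-en-4-ynoate F1. Its zinc acetylide (LiHMDS, THF, −78 °C; then ZnBr2) is added to 24 in the presence of TBSOTf at −40 °C. This silyl-triflate-promoted conjugate alkynylation delivers the alkynyl group to C4a anti to the C8a side arm and traps the enolate as the TBS enol ether of the 1,4-adduct F2. Saegusa–Ito oxidation of F2 (Pd(OAc)2, MeCN, rt) then gives 25.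

Step 15 (ring closure). The alkyne of 26 lies between two acceptors, so 5-exo attack at C4 (the 1,6-mode of the dienoate) could compete with the desired 6-endo attack at C3. The fallback removes the ambiguity by closing the ring before the acrylate exists; it sets out from 24 and comes back at 27. Lithiated 1-methoxy-4-[(prop-2-yn-1-yloxy)methyl]benzene (n-BuLi, then ZnBr2) is added to 24 with TBSOTf as above to give the TBS enol ether of the propargyl adduct F3. Pd(OAc)2 in MeCN converts F3 into the 3-alkynyl enone carrying a CH2OPMB terminus F4. DDQ (2.6 equiv) removes both PMB groups to give the diol F5, whose alkyne is conjugated only with the ring enone. F5 therefore cyclises (DBU cat., CH2Cl2, 0 °C) exclusively by 1,6-oxa-Michael addition to the 3-(hydroxymethyl) pyran F6. MnO2 oxidation gives the 3-formyl pyran F7, and Wittig olefination with tert-butyl (triphenylphosphoranylidene)acetate (CH2Cl2, rt) installs the E acrylate and returns 27.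

Step 10 (organocatalytic annulation). The enamine of the β-alkoxy aldehyde 16 can expel the PMB alkoxide, and the base-mediated ring closure can erode the ee. The fallback replaces catalyst control by auxiliary control; it sets out from 16 and comes back at 18. Pinnick oxidation (NaClO2, NaH2PO4, 2-methylbut-2-ene) gives 3-[(4-methoxybenzyl)oxy]propanoic acid F8. The mixed pivalic anhydride (PivCl, Et3N) is coupled with lithiated (S)-4-benzyloxazolidin-2-one to give the imide F9. Its chlorotitanium enolate (TiCl4, i-Pr2NEt, CH2Cl2, −78 to 0 °C) adds to 17 on the face opposite the benzyl group to give the Michael adduct F10. LiSEt (EtSH, n-BuLi, THF, 0 °C) releases the auxiliary and gives the thioester F11. Fukuyama reduction (Et3SiH, Pd/C, acetone) gives 18, which is cyclised to 19 with LiOH as in step 10.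

**Further compounds**
F1 | step 14 | tert-butyl (E)-pent-2-en-4-ynoate | CC(C)(C)OC(=O)/C=C/C#C
F2 | step 14 | TBS enol ether of the 1,4-adduct of F1 and 24 (alkynyl at C4a trans to the C8a CH2OPMB group) | Cc1cc(OCOC)cc(OCOC)c1C(=O)O[C@H]1[C@H](COCc2ccc(OC)cc2)[C@@H](C#C/C=C/C(=O)OC(C)(C)C)C=C(O[Si](C)(C)C(C)(C)C)[C@@]1(C)O[Si](CC)(CC)CC
F3 | step 15 | TBS enol ether of the 1,4-adduct of PMB propargyl ether and 24 (alkynyl at C4a trans to the C8a CH2OPMB group) | Cc1cc(OCOC)cc(OCOC)c1C(=O)O[C@H]1[C@H](COCc2ccc(OC)cc2)[C@@H](C#CCOCc2ccc(OC)cc2)C=C(O[Si](C)(C)C(C)(C)C)[C@@]1(C)O[Si](CC)(CC)CC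
F4 | step 15 | (1S,2S,6S)-6-{[(4-methoxybenzyl)oxy]methyl}-5-{3-[(4-methoxybenzyl)oxy]prop-1-yn-1-yl}-2-methyl-3-oxo-2-[(triethylsilyl)oxy]cyclohex-4-en-1-yl 2,4-bis(methoxymethoxy)-6-methylbenzoate | Cc1cc(OCOC)cc(OCOC)c1C(=O)O[C@H]1[C@H](COCc2ccc(OC)cc2)C(C#CCOCc2ccc(OC)cc2)=CC(=O)[C@@]1(C)O[Si](CC)(CC)CC
F5 | step 15 | (1S,2S,6S)-6-(hydroxymethyl)-5-(3-hydroxyprop-1-yn-1-yl)-2-methyl-3-oxo-2-[(triethylsilyl)oxy]cyclohex-4-en-1-yl 2,4-bis(methoxymethoxy)-6-methylbenzoate | Cc1cc(OCOC)cc(OCOC)c1C(=O)O[C@H]1[C@H](CO)C(C#CCO)=CC(=O)[C@@]1(C)O[Si](CC)(CC)CC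
F6 | step 15 | (7S,8S,8aS)-3-(hydroxymethyl)-7-methyl-6-oxo-7-[(triethylsilyl)oxy]-1,7,8,8a-tetrahydro-6H-isochromen-8-yl 2,4-bis(methoxymethoxy)-6-methylbenzoate | Cc1cc(OCOC)cc(OCOC)c1C(=O)O[C@H]1[C@@H]2COC(CO)=CC2=CC(=O)[C@@]1(C)O[Si](CC)(CC)CC
F7 | step 15 | (7S,8S,8aS)-3-formyl-7-methyl-6-oxo-7-[(triethylsilyl)oxy]-1,7,8,8a-tetrahydro-6H-isochromen-8-yl 2,4-bis(methoxymethoxy)-6-methylbenzoate | Cc1cc(OCOC)cc(OCOC)c1C(=O)O[C@H]1[C@@H]2COC(C=O)=CC2=CC(=O)[C@@]1(C)O[Si](CC)(CC)CC
F8 | step 10 | 3-[(4-methoxybenzyl)oxy]propanoic acid | COc1ccc(COCCC(=O)O)cc1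
F9 | step 10 | (S)-4-benzyl-3-{3-[(4-methoxybenzyl)oxy]propanoyl}oxazolidin-2-one | COc1ccc(COCCC(=O)N2[C@@H](Cc3ccccc3)COC2=O)cc1
F10 | step 10 | (S)-4-benzyl-3-[(S)-2-{[(4-methoxybenzyl)oxy]methyl}-5-oxoheptanoyl]oxazolidin-2-one | O=C(N1[C@@H](Cc2ccccc2)COC1=O)[C@H](COCc1ccc(OC)cc1)CCC(=O)CC
F11 | step 10 | S-ethyl (S)-2-{[(4-methoxybenzyl)oxy]methyl}-5-oxoheptanethioate | CCSC(=O)[C@H](COCc1ccc(OC)cc1)CCC(=O)CC
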